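## Retrosynthetic overview

1. **Feature.** Two mirror-image trans-quinolizidin-2-one units (ring A N–C4–C3(Me)–C2(=O)–C1–C10, ring B N–C6–C7–C8–C9–C10) are tied head to tail into a 16-membered carbocycle by two bare linkers C9–Ca–Cb–Cc–Cd–Ce–C1′. Nothing marks Cc–Cd, so this bond can be made as an alkene, and a sulfur atom can hold its place beforehand.
2. **Key disconnection.** Both Cc=Cd bonds come from a double Ramberg–Bäcklund loss of SO2 from the 18-membered bis-sulfone (Cc–SO2–Cd in each linker), with C2 and C2′ masked as ethylene ketals. Hydrogenation and ketal hydrolysis finish the synthesis.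
3. **Macrocycle.** The 18-membered ring comes from two thiolate alkylations at Cc between the two enantiomers of one monomer ketal (C9 arm (CH2)3Cl, C1 arm (CH2)2S-PMB). Sulfur is bonded to Cd before nitrogen becomes basic, because a leaving group on the axial C1 arm would lie 1,3-diaxial to the N lone pair and close a five-membered ammonium ring.
4. **Monomer.** Ring A comes from lactam reduction and intramolecular Mannich closure (C1–C10) of a piperidin-2-one that carries the methacrylate-derived N–C4–C3(Me)–C2 chain and the C9 arm.
5. **Ring order.** Ring B (bought) → ring A → 18-membered dithia ring → 17-membered → 16-membered carbocycle.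

Key step: step 16

Remark: the target SMILES has an inversion centre (each stereocentre of one half is mirrored in the other), so Petrosin A is treated as the meso compound. Compounds 3–18 are racemic or stereoisomer mixtures, and 17 and 18 are drawn as one enantiomer. PMB = 4-methoxybenzyl. C10 is position 9a in the quinolizine names.

## Route

Step 1
Reactants: 1 piperidin-2-one; 2 methyl methacrylate
Product: 3 methyl 2-methyl-3-(2-oxopiperidin-1-yl)propanoate (racemic)
Conditions: KOt-Bu (0.1 equiv), BHT (trace), THF, 0 → 40 °C
Reagents that add atoms: none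
Why: Base-catalysed aza-Michael addition in which the lactam N-anion adds to the methacrylate β-carbon (future C4) and proton transfer from fresh lactam carries the chain; C3 forms racemic and stays epimerisable until step 7.

Step 2
Reactants: 3 methyl 2-methyl-3-(2-oxopiperidin-1-yl)propanoate
Product: 4 N-methoxy-N,2-dimethyl-3-(2-oxopiperidin-1-yl)propanamide (racemic Weinreb amide)
Conditions: MeNH(OMe)·HCl, i-PrMgCl, THF, −20 → 0 °C
Reagents that add atoms: N,O-dimethylhydroxylamine hydrochloride, CNOC.Cl
Why: Weinreb amidation of the ester by the magnesium amide of N,O-dimethylhydroxylamine; the tertiary lactam carbonyl is much less electrophilic and should be left alone at this temperature.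

Step 3
Reactants: 5 (4-methoxyphenyl)methanethiol; 6 1-bromo-3-chloropropane
Product: 7 3-chloropropyl 4-methoxybenzyl sulfide
Conditions: K2CO3, acetone, 23 °C
Reagents that add atoms: none
Why: SN2 S-alkylation of a thiolate in which bromide leaves far faster than chloride, so sulfur becomes bonded to the future Cd at a stage where no amine exists.

Step 4
Reactants: 7 3-chloropropyl 4-methoxybenzyl sulfide; 4 Weinreb amide
Product: 9 1-{6-[(4-methoxybenzyl)sulfanyl]-2-methyl-3-oxohexyl}piperidin-2-one (racemic), via Grignard reagent 8 (not isolated)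
Conditions: Mg, I2 (cat.), THF, reflux; then 4, THF, 0 °C; aq NH4Cl
Reagents that add atoms: none
Why: Grignard formation followed by Weinreb ketone synthesis, where chelation stops the addition at the ketone level and delivers C2 bearing C1, Ce, Cd and the protected sulfur.

Step 5
Reactants: 9 keto lactam; 10 ethane-1,2-diol
Product: 11 1-[2-(2-{3-[(4-methoxybenzyl)sulfanyl]propyl}-1,3-dioxolan-2-yl)propyl]piperidin-2-one (racemic)
Conditions: TsOH·H2O (cat.), benzene, reflux, Dean–Stark
Reagents that add atoms: none
Why: Acid-catalysed ketalisation with azeotropic removal of water masks C2 against the enolate chemistry of step 6 and the hydride of step 7.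

Step 6
Reactants: 11 ketal lactam; 12 1-chloro-3-iodopropane
Product: 14 3-(3-chloropropyl)-1-[2-(2-{3-[(4-methoxybenzyl)sulfanyl]propyl}-1,3-dioxolan-2-yl)propyl]piperidin-2-one (both diastereomers; racemic), via lithium enolate 13 (not isolated)
Conditions: LiN(i-Pr)2 (1.05 equiv), THF, −78 °C; then 12, −78 → −20 °C
Reagents that add atoms: none
Why: Lactam enolate alkylation (SN2 at the iodide end of the dihalide) puts the Ca–Cb–Cc arm on C9 with chloride as a dormant leaving group; C9 forms without control relative to C3, which is harmless because C3 is equilibrated in step 7.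

Step 7
Reactants: 14 alkylated ketal lactam
Product: 17 rac-(1R*,3R*,9R*,9aS*)-9-(3-chloropropyl)-1-{2-[(4-methoxybenzyl)sulfanyl]ethyl}-3-methyloctahydro-2H-quinolizin-2-one (trans-fused; H9 anti to H10; H1 syn to H10; C9 chain and C3 methyl equatorial; C1 chain axial), via carbinolamine 15 (not isolated), via keto iminium chloride 16 (not isolated)
Conditions: i-Bu2AlH (1.2 equiv), toluene, −78 °C; then 2 M aq HCl–THF, −78 → 45 °C; aq K2CO3; chromatography
Reagents that add atoms: water, O
Why: Partial reduction of the tertiary lactam gives a carbinolamine that ionises in acid to the C10 iminium ion while the dioxolane is hydrolysed, and the C1 enol closes ring A by an intramolecular Mannich reaction; attack anti to a pseudo-axial C9 chain avoids the peri (syn-pentane) clash of the C1 and C9 chains and should set H9/H10 anti, after which acid enolisation lets C1 and C3 settle with methyl equatorial and the C1 chain axial, the only trans-fused arrangement free of both that clash and a 1,3-diaxial pair.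

Step 8
Reactants: 17 quinolizidinone; 10 ethane-1,2-diol
Product: 18 rac-(1′R*,3′R*,9′R*,9a′S*)-9′-(3-chloropropyl)-1′-{2-[(4-methoxybenzyl)sulfanyl]ethyl}-3′-methyloctahydrospiro[1,3-dioxolane-2,2′-quinolizine] (ethylene ketal of 17)
Conditions: 10 (10 equiv), TsOH·H2O (1.5 equiv), benzene, reflux, Dean–Stark; aq K2CO3
Reagents that add atoms: none
Why: Acid-catalysed ketalisation with more than one equivalent of acid so that nitrogen stays protonated; the C1-axial/C3-equatorial arrangement should persist because each C1 or C3 epimer of the ketal would suffer the peri clash or a 1,3-diaxial contact, and from here on C1 and C3 are locked.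

Step 9
Reactants: 18 racemic monomer ketal
Product: 19 (1′R,3′R,9′R,9a′S) enantiomer of 18 and 20 (1′S,3′S,9′S,9a′R) enantiomer of 18
Conditions: preparative SFC, amylose tris(3,5-dimethylphenylcarbamate) phase, CO2–MeOH–Et2NH
Reagents that add atoms: none
Why: Enantiomer separation on a chiral stationary phase of a configurationally locked amine with a UV-active PMB group; both antipodes are needed in equal amount for the meso target, and which one takes which role below is immaterial.

Step 10
Reactants: 19 (1′R,3′R,9′R,9a′S) monomer ketal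
Product: 21 iodide of 19 (C9 arm (CH2)3I; C1 arm (CH2)2S-PMB; same configuration)
Conditions: NaI (5 equiv), acetone, reflux, dark; used at once
Reagents that add atoms: sodium iodide, [Na+].[I-]
Why: Finkelstein halide exchange driven by precipitation of NaCl; the equatorial C9 chain cannot reach the N lone pair, which points to the opposite face and is screened by the axial C1 chain, so quaternisation should not compete.

Step 11
Reactants: 20 (1′S,3′S,9′S,9a′R) monomer ketal
Product: 23 thiol of 20 (C1 arm (CH2)2SH; C9 arm (CH2)3Cl; same configuration), via mercury thiolate 22 (not isolated)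
Conditions: Hg(O2CCF3)2 (1.1 equiv), anisole, TFA, 0 °C; evaporate; H2S, EtOAc; filter; degassed aq NaHCO3; used at once
Reagents that add atoms: none
Why: Soft-metal-assisted acidolysis of an S-PMB thioether, in which divalent mercury binds sulfur, the PMB cation is trapped by anisole and H2S frees the thiol; the ketal should survive because the protonated nitrogen β to C2 disfavours the oxocarbenium ion.

Step 12
Reactants: 21 iodide; 23 thiol
Product: 24 open heterochiral dimer (Cc of the 19-derived unit joined through sulfur to Cd of the 20-derived unit; the first unit keeps its C1 arm (CH2)2S-PMB and the second its C9 arm (CH2)3Cl; both C2 as ethylene ketals)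
Conditions: Cs2CO3 (2 equiv), degassed DMF, 0 → 23 °C
Reagents that add atoms: none
Why: SN2 thioether formation in which the caesium thiolate takes the primary iodide far faster than either primary chloride, so only the crossed head-to-tail Cc–S bond should form.

Step 13
Reactants: 24 open dimer
Product: 26 thiol chloride dimer (as 24 with the C1 arm (CH2)2SH free), via mercury thiolate 25 (not isolated)
Conditions: Hg(O2CCF3)2 (2.2 equiv), anisole, TFA, 0 °C; evaporate; H2S, EtOAc; filter; degassed aq NaHCO3; used at once
Reagents that add atoms: none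
Why: The same mercury-assisted S-PMB cleavage as in step 11; the dialkyl thioether link only binds the metal reversibly because it has no stabilised cation to lose, and the primary chloride is inert.

Step 14
Reactants: 26 thiol chloride dimer
Product: 27 meso 18-membered dithia macrocycle (bis(quinolizidine ethylene ketal) with each linker C9–Ca–Cb–Cc–S–Cd–Ce–C1′)
Conditions: slow addition to Cs2CO3 (5 equiv), NaI (0.2 equiv), DMF, 60 °C, final 1 mM, argon
Reagents that add atoms: none
Why: Intramolecular SN2 thioether formation of a caesium thiolate under high dilution with iodide catalysis at the chloride closes the 18-membered ring head to tail, and because the two units are enantiomers the product is centrosymmetric.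

Step 15
Reactants: 27 dithia macrocycle
Product: 29 meso 18-membered bis-sulfone of the bis(quinolizidine ethylene ketal) (each linker C9–Ca–Cb–Cc–SO2–Cd–Ce–C1′), via bis-ammonium salt 28 (not isolated)
Conditions: TFA (4 equiv), CH2Cl2, 0 °C; mCPBA (4.5 equiv), 0 → 23 °C; aq Na2SO3; aq K2CO3
Reagents that add atoms: 3-chloroperoxybenzoic acid (mCPBA), OOC(=O)c1cccc(Cl)c1
Why: Peracid oxidation of sulfide through sulfoxide to sulfone, with both amines masked as ammonium trifluoroacetates and thus inert to the electrophilic oxidant, in a water-free medium that spares the ketals.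

Step 16
Reactants: 29 bis-sulfone
Product: 35 meso 16-membered diene bis(ethylene ketal) with Cc=Cd in both linkers (drawn E/E; Z isomers are carried along), via bromo sulfone 30 (not isolated), via episulfone 31 (not isolated), via ene sulfone 32 (not isolated), via bromo ene sulfone 33 (not isolated), via ene episulfone 34 (not isolated)
Conditions: KOH/Al2O3 (excess), CBr2F2 (excess), t-BuOH–CH2Cl2, 0 → 23 °C, dark
Reagents that add atoms: none
Why: Supported KOH deprotonates a sulfone α-CH2 (Cc or Cd, drawn at Cc), the carbanion takes bromine from CBr2F2, deprotonation at the other α-carbon displaces bromide in a 1,3-elimination to the episulfone, and this loses SO2 to leave Cc=Cd; the sequence then repeats at the second sulfone. This is the Ramberg–Bäcklund reaction in its one-flask halogenative form, a variant well used for macrocyclic alkenes. The 16-membered carbocycle is not closed end to end but arises by two one-atom contractions, 18 to 17 to 16, each through a 3-exo-tet closure to a transient three-membered episulfone, so the entropic price was already paid in step 14. No stereocentre is created, and alkene geometry is left uncontrolled because both isomers give the same linker in step 17. The step needs carbanion formation and halogenation only at the four α-sulfonyl carbons: the ketals remove every enolisable position so C1 and C3 can neither epimerise nor be brominated, C9 and C10 carry no acidic hydrogen, either α-carbon of a sulfone leads to the same alkene, and the tertiary amines have no N–H and a lone pair screened by the axial C1 chain. Low temperature, darkness and t-BuOH as carbene trap should limit attack of the bromine donor or of difluorocarbene on nitrogen and on the new alkenes.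

Step 17
Reactants: 35 diene bis-ketal
Product: 36 meso 16-membered saturated bis(ethylene ketal) (each linker C9–(CH2)5–C1′)
Conditions: H2 (1 atm), Pd/C (10 wt % palladium on carbon), EtOH, 23 °C
Reagents that add atoms: none
Why: Heterogeneous catalytic hydrogenation of two unhindered disubstituted alkenes, which merges all E/Z isomers into one compound and touches no stereocentre, with no sulfur left to poison the catalyst.

Step 18
Reactants: 36 saturated bis-ketal
Product: 37 Petrosin A
Conditions: 3 M aq HCl, THF, 50 °C; aq NaHCO3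
Reagents that add atoms: water, O
Why: Acid-catalysed ketal hydrolysis, which needs forcing acid because of the β-ammonium groups; C1 and C3 already hold the arrangement preferred under enolising conditions (step 7), so they should be retained.

## Compound list

1 | piperidin-2-one | O=C1CCCCN1 | starting material
2 | methyl methacrylate | C=C(C)C(=O)OC | starting material
3 | methyl 2-methyl-3-(2-oxopiperidin-1-yl)propanoate (racemic) | O=C1CCCCN1CC(C)C(=O)OC | intermediate
4 | N-methoxy-N,2-dimethyl-3-(2-oxopiperidin-1-yl)propanamide (racemic) | O=C1CCCCN1CC(C)C(=O)N(C)OC | intermediate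
5 | (4-methoxyphenyl)methanethiol | COc1ccc(CS)cc1 | starting material
6 | 1-bromo-3-chloropropane | ClCCCBr | starting material
7 | 3-chloropropyl 4-methoxybenzyl sulfide | ClCCCSCc1ccc(OC)cc1 | intermediate
8 | 3-[(4-methoxybenzyl)sulfanyl]propylmagnesium chloride | Cl[Mg]CCCSCc1ccc(OC)cc1 | intermediate
9 | 1-{6-[(4-methoxybenzyl)sulfanyl]-2-methyl-3-oxohexyl}piperidin-2-one (racemic) | O=C1CCCCN1CC(C)C(=O)CCCSCc2ccc(OC)cc2 | intermediate
10 | ethane-1,2-diol | OCCO | starting material
11 | ethylene ketal of 9 (racemic) | O=C1CCCCN1CC(C)C2(CCCSCc3ccc(OC)cc3)OCCO2 | intermediate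
12 | 1-chloro-3-iodopropane | ClCCCI | starting material
13 | lithium enolate of 11 | [Li]OC1=CCCCN1CC(C)C2(CCCSCc3ccc(OC)cc3)OCCO2 | intermediate
14 | 3-(3-chloropropyl) derivative of 11 (diastereomer mixture, racemic) | O=C1C(CCCCl)CCCN1CC(C)C2(CCCSCc3ccc(OC)cc3)OCCO2 | intermediate
15 | carbinolamine (2-hydroxypiperidine from 14) | OC1C(CCCCl)CCCN1CC(C)C2(CCCSCc3ccc(OC)cc3)OCCO2 | intermediate
16 | keto iminium chloride (C10=N+, C2 ketone free) | [Cl-].O=C(CCCSCc1ccc(OC)cc1)C(C)C[N+]2=CC(CCCCl)CCC2 | intermediate
17 | rac-(1R*,3R*,9R*,9aS*)-9-(3-chloropropyl)-1-{2-[(4-methoxybenzyl)sulfanyl]ethyl}-3-methyloctahydro-2H-quinolizin-2-one | C[C@@H]1CN2CCC[C@H](CCCCl)[C@H]2[C@@H](CCSCc3ccc(OC)cc3)C1=O | intermediate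
18 | ethylene ketal of 17 (racemic) | C[C@@H]1CN2CCC[C@H](CCCCl)[C@H]2[C@@H](CCSCc3ccc(OC)cc3)C14OCCO4 | intermediate
19 | (1′R,3′R,9′R,9a′S) enantiomer of 18 | C[C@@H]1CN2CCC[C@H](CCCCl)[C@H]2[C@@H](CCSCc3ccc(OC)cc3)C14OCCO4 | intermediate
20 | (1′S,3′S,9′S,9a′R) enantiomer of 18 | C[C@H]1CN2CCC[C@@H](CCCCl)[C@@H]2[C@H](CCSCc3ccc(OC)cc3)C14OCCO4 | intermediate
21 | iodide of 19 | C[C@@H]1CN2CCC[C@H](CCCI)[C@H]2[C@@H](CCSCc3ccc(OC)cc3)C14OCCO4 | intermediate
22 | mercury thiolate from 20 (S–Hg–O2CCF3) | C[C@H]1CN2CCC[C@@H](CCCCl)[C@@H]2[C@H](CCS[Hg]OC(=O)C(F)(F)F)C13OCCO3 | intermediate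
23 | thiol of 20 | C[C@H]1CN2CCC[C@@H](CCCCl)[C@@H]2[C@H](CCS)C13OCCO3 | intermediate
24 | open heterochiral dimer (one thioether link, one S-PMB arm, one chloride arm) | C[C@@H]1CN2CCC[C@H](CCCSCC[C@H]3[C@H]4[C@H](CCCCl)CCCN4C[C@H](C)C35OCCO5)[C@H]2[C@@H](CCSCc6ccc(OC)cc6)C17OCCO7 | intermediate
25 | mercury thiolate from 24 | C[C@@H]1CN2CCC[C@H](CCCSCC[C@H]3[C@H]4[C@H](CCCCl)CCCN4C[C@H](C)C35OCCO5)[C@H]2[C@@H](CCS[Hg]OC(=O)C(F)(F)F)C17OCCO7 | intermediate
26 | thiol chloride dimer | C[C@@H]1CN2CCC[C@H](CCCSCC[C@H]3[C@H]4[C@H](CCCCl)CCCN4C[C@H](C)C35OCCO5)[C@H]2[C@@H](CCS)C17OCCO7 | intermediate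
27 | meso 18-membered dithia macrocycle, bis-ketal | C[C@@H]1CN2CCC[C@@H]3CCCSCC[C@@H]4C6(OCCO6)[C@@H](C)CN5CCC[C@@H](CCCSCC[C@@H](C17OCCO7)[C@H]32)[C@H]45 | intermediate
28 | bis(trifluoroacetate) salt of 27 | C[C@@H]1C[NH+]2CCC[C@@H]3CCCSCC[C@@H]4C6(OCCO6)[C@@H](C)C[NH+]5CCC[C@@H](CCCSCC[C@@H](C17OCCO7)[C@H]32)[C@H]45.[O-]C(=O)C(F)(F)F.[O-]C(=O)C(F)(F)F | intermediate
29 | meso 18-membered bis-sulfone, bis-ketal | C[C@@H]1CN2CCC[C@@H]3CCCS(=O)(=O)CC[C@@H]4C6(OCCO6)[C@@H](C)CN5CCC[C@@H](CCCS(=O)(=O)CC[C@@H](C17OCCO7)[C@H]32)[C@H]45 | intermediate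
30 | α-bromo sulfone (Br drawn at Cc of one linker, CHBr undefined) | C[C@@H]1CN2CCC[C@@H]3CCC(Br)S(=O)(=O)CC[C@@H]4C6(OCCO6)[C@@H](C)CN5CCC[C@@H](CCCS(=O)(=O)CC[C@@H](C17OCCO7)[C@H]32)[C@H]45 | intermediate
31 | episulfone in one linker (Cc and Cd bridged by SO2) | C[C@@H]1CN2CCC[C@@H]3CCC8S(=O)(=O)C8C[C@@H]4C6(OCCO6)[C@@H](C)CN5CCC[C@@H](CCCS(=O)(=O)CC[C@@H](C17OCCO7)[C@H]32)[C@H]45 | intermediate
32 | 17-membered ene sulfone | C[C@@H]1CN2CCC[C@@H]3CC/C=C/C[C@@H]4C6(OCCO6)[C@@H](C)CN5CCC[C@@H](CCCS(=O)(=O)CC[C@@H](C17OCCO7)[C@H]32)[C@H]45 | intermediate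
33 | α-bromo derivative of 32 | C[C@@H]1CN2CCC[C@@H]3CC/C=C/C[C@@H]4C6(OCCO6)[C@@H](C)CN5CCC[C@@H](CCC(Br)S(=O)(=O)CC[C@@H](C17OCCO7)[C@H]32)[C@H]45 | intermediate
34 | episulfone from 33 | C[C@@H]1CN2CCC[C@@H]3CC/C=C/C[C@@H]4C6(OCCO6)[C@@H](C)CN5CCC[C@@H](CCC8S(=O)(=O)C8C[C@@H](C17OCCO7)[C@H]32)[C@H]45 | intermediate
35 | meso 16-membered diene bis(ethylene ketal) (drawn E,E) | C[C@@H]1CN2CCC[C@@H]3CC/C=C/C[C@@H]4C6(OCCO6)[C@@H](C)CN5CCC[C@@H](CC/C=C/C[C@@H](C17OCCO7)[C@H]32)[C@H]45 | intermediate
36 | meso 16-membered saturated bis(ethylene ketal) | C[C@@H]1CN2CCC[C@@H]3CCCCC[C@@H]4C6(OCCO6)[C@@H](C)CN5CCC[C@@H](CCCCC[C@@H](C17OCCO7)[C@H]32)[C@H]45 | intermediate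
37 | Petrosin A | C[C@@H]1CN2CCC[C@@H]3CCCCC[C@@H]4C(=O)[C@@H](C)CN5CCC[C@@H](CCCCC[C@@H](C1=O)[C@H]32)[C@H]45 | target

## Step count

- Total step count: 18.
- Longest linear sequence: 16 steps (1, 2, 4–9, 10 or 11, 12–18).

## Steps most likely to fail

**Step 16 (key step).**
- *What may go wrong:* bromine transfer or difluorocarbene attack at the tertiary amines, repeated halogenation of one α-carbon before the episulfone closes, or a stalled second extrusion.
- *Fallback:* it sets out from 27 and returns at 35, and it installs the halogen at the sulfide oxidation level so that no polyhalomethane or carbene is ever in the flask.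
- As its bis(trifluoroacetate), 27 is chlorinated with N-chlorosuccinimide in CH2Cl2 (chlorosulfonium ion, then Pummerer-type shift) to the bis(α-chloro sulfide) F1.
- F1 is oxidised without purification with mCPBA to the bis(α-chloro sulfone) F2.
- KOt-Bu in THF (−78 → 0 °C) then performs the classical Ramberg–Bäcklund reaction of a preformed α-halo sulfone. Either regiochemistry of chlorination leads to the same Cc=Cd bond.

**Step 7.**
- *What may go wrong:* poor facial selectivity of the Mannich closure at C10 relative to C9, or over-reduction of the lactam.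
- *Fallback:* it sets out from 4 and returns at 17, and it separates the two stereochemical decisions.
- MeMgBr converts 4 into the methyl ketone F3, which is ketalised with 10 to the dioxolane F4 and alkylated (LiN(i-Pr)2, then 12) to the chloropropyl lactam F5.
- i-Bu2AlH and aqueous acid give, by the same closure but with C1 unsubstituted, the quinolizidinone F6.
- Warming F6 in AcOH–NaOAc lets C1–C10 reopen and reclose (retro-Mannich/Mannich). Without a C1 chain the all-equatorial trans-fused isomer with H9 anti to H10 should be clearly preferred.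
- 1,1-Dimethylhydrazine gives the hydrazone F7.
- Separately, 5 is alkylated with 1-bromo-2-chloroethane to the 2-chloroethyl sulfide F8, which is exchanged with NaI to the 2-iodoethyl sulfide F9.
- LiN(i-Pr)2 deprotonates F7 at the less substituted C1. The aza-enolate should take F9 along the axial trajectory, on the face opposite H10, to give the alkylated hydrazone F10.
- Two-phase hydrolysis of F10 with aqueous oxalic acid returns 17.

**Step 18.**
- *What may go wrong:* epimerisation at C3 or C1 by enolisation, or reopening of C1–C10, during the forcing hydrolysis of the β-ammonium ketals.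
- *Fallback:* it sets out from 36 and returns at 37. It stops trying to preserve configuration kinetically and uses a thermodynamic funnel instead.
- Hydrolysis is driven to completion (6 M aq HCl, 80 °C), accepting leakage to species such as the mono-C3 epimer F11.
- The crude ketone mixture is equilibrated with DBU in MeOH, so that C1 and C3 resettle into the C1-axial/C3-equatorial arrangement.
- The centrosymmetric 37 is removed by crystallisation and the mother liquors are re-equilibrated.

Further compounds
F1 | step 16 | bis(α-chloro sulfide) of 27 (Cl drawn at Cc, CHCl undefined) | C[C@@H]1CN2CCC[C@@H]3CCC(Cl)SCC[C@@H]4C6(OCCO6)[C@@H](C)CN5CCC[C@@H](CCC(Cl)SCC[C@@H](C17OCCO7)[C@H]32)[C@H]45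
F2 | step 16 | bis(α-chloro sulfone) | C[C@@H]1CN2CCC[C@@H]3CCC(Cl)S(=O)(=O)CC[C@@H]4C6(OCCO6)[C@@H](C)CN5CCC[C@@H](CCC(Cl)S(=O)(=O)CC[C@@H](C17OCCO7)[C@H]32)[C@H]45
F3 | step 7 | 1-(2-methyl-3-oxobutyl)piperidin-2-one (racemic) | CC(=O)C(C)CN1CCCCC1=O
F4 | step 7 | ethylene ketal of F3 | CC(CN1CCCCC1=O)C2(C)OCCO2
F5 | step 7 | 3-(3-chloropropyl) derivative of F4 (diastereomer mixture) | CC(CN1CCCC(CCCCl)C1=O)C2(C)OCCO2
F6 | step 7 | rac-9-(3-chloropropyl)-3-methyloctahydro-2H-quinolizin-2-one (trans-fused, all-equatorial) | C[C@@H]1CN2CCC[C@H](CCCCl)[C@H]2CC1=O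
F7 | step 7 | N,N-dimethylhydrazone of F6 | C[C@@H]1CN2CCC[C@H](CCCCl)[C@H]2CC1=NN(C)C
F8 | step 7 | 2-chloroethyl 4-methoxybenzyl sulfide | ClCCSCc1ccc(OC)cc1
F9 | step 7 | 2-iodoethyl 4-methoxybenzyl sulfide | ICCSCc1ccc(OC)cc1
F10 | step 7 | N,N-dimethylhydrazone of 17 (C1 chain axial) | C[C@@H]1CN2CCC[C@H](CCCCl)[C@H]2[C@@H](CCSCc3ccc(OC)cc3)C1=NN(C)C
F11 | step 18 | mono-C3 epimer of Petrosin A | C[C@H]1CN2CCC[C@@H]3CCCCC[C@@H]4C(=O)[C@@H](C)CN5CCC[C@@H](CCCCC[C@@H](C1=O)[C@H]32)[C@H]45
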